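## Structural features

The target 18 is a 2,3-trans flavanonol 3-methyl ether: ring C is a chroman-4-one fused to ring A, which carries hydroxyls at C5 and C6 and a methoxy group at C7, while C2 bears ring B (2,3-dihydroxy-4-methoxyphenyl) and C3 bears a methoxy group. C2 and C3 are neighbouring stereocentres, both R, so ring B and the C3 methoxy group are trans. The fragile parts are the two catechols (air oxidation to ortho-quinones), the enolisable C3, and the β-aryloxy ketone O1–C2–C3–C4=O, which base can open by loss of the O1 phenoxide from the C3 enolate and which is easily dehydrogenated to a flavonol. The carbon skeleton is simple; the real difficulty is the absolute configuration at C2 in a ring that opens readily, the distribution of seven oxygens as three methyl ethers and four free hydroxyls, and a 5,6,7-trioxygenated ring A whose C6 oxygen is absent from simple acetophenones. The key step uses the fact that O1 is an ether oxygen ortho to the ring A carbon (C4a) that bears C4. If O1 carries ring B as a benzyl group and C4 is the ketone of an aryl glyoxylate, the C2 hydrogens stand in a 1,6 relationship to the C4 carbonyl oxygen, so light can transfer one of them and join C2 to C4. That C2–C4 bond is not part of 18; it is removed when C2 shifts from C4 to the adjacent carbon (the future C3), which enlarges the five-membered ring to ring C.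

## Logic of the disconnections

18 ⇒ 17. The C–O bonds cut are those of two diphenylmethylene ketals spanning O5/O6 and O2'/O3'. This masks both catechols with groups that have no hydrogen near C4 and that leave under neutral conditions, so 17 has no free phenol and no oxidisable catechol. The forward step must cleave two ketals without touching the O1–C2 benzylic bond, the C4 ketone or the two stereocentres.

17 ⇒ 16. The O–CH3 bond at C3 is cut, because the C3 oxygen is born as a free hydroxyl in the ring expansion. 16 has a single hydroxyl, so no selectivity among oxygens is needed. The forward methylation must avoid enolate formation.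

16 ⇒ 15 ⇒ 14. The C2–C3 bond is cut and C2 is reconnected to C4 (retro α-ketol shift). Ring C contracts to a dihydrofuran, the C3 stereocentre disappears into a formyl group, and only C2 remains to be controlled. The forward shift must move C2 and not the ring A carbon, with retention at C2, and must leave C3 trans to ring B. 15 is taken back to 14 by adjusting the oxidation level of the exocyclic carbon.

14 ⇒ 13. The exocyclic carbon is returned to the ester level and the chiral alcohol is re-attached. This brings back the auxiliary that makes the two C2 configurations separable. The forward step is a plain hydride reduction.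

13 ⇒ 12. The C2–C4 bond is cut (retro photocyclisation). This opens the five-membered ring and removes both ring stereocentres, leaving an aryl α-keto ester with an ortho benzyl ether. The forward step must abstract hydrogen only from the O1–CH2 group, close cis, and give 13 in a form separable from the diastereomer of opposite ring configuration.

12 ⇒ 10 + 11. The ester C–O bond is cut, giving an aryl glyoxylic acid and a cheap chiral alcohol. The forward step is an esterification of a hindered α-keto acid under neutral conditions.

10 ⇒ 9. The two C–O bonds of the carboxyl group are cut back to a methyl group. The two acetyl carbons are C4 and the future C3, so no C–C bond has to be made on the crowded ring A. The forward oxidation must spare the benzylic ether.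

9 ⇒ 8 + 4. The O1–C2 ether bond is cut, which is the convergent union of rings A and B. The forward step must alkylate a hydrogen-bonded phenol without acid and without a labile benzylic halide.

8 ⇒ 7 + 2, and 7 ⇒ 5 (through 6). The ketal C–O bonds and the C6–O bond are cut. In 5 the two hydroxyls are equivalent, so para-hydroxylation can give only one isomer. Only the vicinal pair of 7 can form a five-membered ketal, so the hydroxyl left free is necessarily O1. The forward steps must cope with the air sensitivity of 7.

4 ⇒ 3 ⇒ 1 + 2. A C–H bond (aldehyde reduction) and the ring B ketal are cut, leading to a commercial catechol aldehyde. The gain is a stable, fully protected ring B building block; the forward steps are routine.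

## Other disconnections considered

Alternative 1: The cut is C4a–C5, with C5 to C8 of ring A coming from a four-membered ring, so that ring A is built last.
- **Forward step:** heating cyclobutenone A1 should open its four-membered ring in a four-electron electrocyclic process. The ketene carbon so formed bonds to C4a in a six-electron electrocyclisation, and tautomerisation then gives phenol A2.
- **In favour:** both stereocentres would be set early, on the heterocyclic half of A1, possibly by asymmetric catalysis, so no material is lost in a separation of diastereomers. On this point the alternative is better than the chosen plan. The 5-hydroxyl is born free, and the key step is a reagent-free isomerisation, equal to step 8 in atom economy.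
- **Against:** A2 has a methyl ether at O6 where 18 has a free hydroxyl. One of four methyl ethers would have to be cleaved selectively, or the two alkoxy groups of A1 made different from the outset. The carbon substituent on the sp3 carbon of A1 must rotate inward for closure, whereas outward rotation is normally preferred. Ring opening is reversible, but the ring-opened form may still be lost to dimerisation or capture. A1 needs a multi-step assembly, and its C3 stereocentre, α to the enone carbonyl, must survive prolonged heating.
- **Comparison:** on structure, the chosen plan differentiates all ring A oxygens from 5 with one hydroxylation, while the alternative delivers the wrong group at O6. On mechanism the two are equal in kind (heat-driven versus light-driven isomerisation). On step economy the alternative is expected to be longer than twelve steps once the assembly of A1 and the O6 correction are counted.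

Alternative 2: The cut is C3–C4.
- **Forward step:** a chiral triazolylidene carbene adds to the ring A aldehyde of dialdehyde A3. The resulting acyl-anion equivalent attacks the aliphatic aldehyde and closes ring C as ketol A4.
- **In favour:** the 3-hydroxychroman-4-one forms directly, with no five-membered ring and no migration whose regiochemistry must be trusted. That is better than the chosen plan. The stereocentre of A3 is α to an aldehyde and racemises easily, so a chiral catalyst could in principle funnel racemic A3 into one stereoisomer. That is also better than step 8, where at most half of 12 becomes 13. The end game after A4 (O-methylation, hydrogenolysis) is the same as after 16, so the two are equal there.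
- **Against:** the donor aldehyde is electron-rich and flanked by two ortho oxygens, so it is the less reactive of the two toward the carbene. The aliphatic aldehyde can itself become the donor, leading to closure with the opposite regiochemistry or to homo-coupling. Ring closures between two aldehydes are less developed than aldehyde–ketone closures. A3 is a sensitive α-aryl-α-aryloxy acetaldehyde, and A4 is labile under the basic conditions that generate the carbene.
- **Comparison:** on structure the protecting-group logic is equal (benzyl ethers versus ketals). On mechanism the alternative depends on chemoselectivity between two aldehydes, whereas in step 8 the site of reaction is fixed by geometry. On step economy it is comparable or one to two steps shorter (equal or slightly better), with more risk concentrated in the key step.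

Alternative 3: The cut is O1–C8a.
- **Forward step:** Ag2O oxidises the free ring A catechol of A5 to the 5,6-ortho-quinone A6. The C2 hydroxyl adds 6-endo to C8a, which is β to the C5 quinone carbonyl and, through C4a, to the C4 ketone. Tautomerisation restores the catechol in A7.
- **In favour:** ring A needs no oxygen at C8a beforehand, so neither a hydroxylation of ring A nor an O1 benzylation is required. The C3 methoxy group is present from the start, so no late methylation of a sensitive ketol is needed, which is better than the chosen plan. The C2–O bond is not broken on closure, and only one deprotection follows, which is better in step economy.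
- **Against:** A7 is more electron-rich than A5 and can be oxidised further. A6 carries a β-hydroxy ketone and can undergo retro-aldol cleavage, destroying both stereocentres, or intermolecular addition and dimerisation. Addition at C7 with loss of methoxide is conceivable. A5 must carry a free catechol beside benzyl ethers.
- **Comparison:** on structure the alternative is better in protecting-group and redox economy. On mechanism the chosen plan is safer, because step 8 is a redox-neutral isomerisation of a fully protected substrate, whereas this closure runs on an unprotected, oxidation-prone one. On step economy the alternative is shorter (better), but depends on close control of the oxidant.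

Key step: step 8

Assumption: 1, 2, 5 and 11 are purchased; flavonoid numbering (O1, C2, C3, C4, C4a to C8a, primed ring B) is used for every intermediate, also before ring C exists.

Remarks on the design:
- Rings A and B are joined by a Mitsunobu reaction of benzylic alcohol 4, because a 2,3,4-trioxygenated benzyl bromide would be labile and would cost an extra step.
- Aldehyde 15 is oxidised and rearranged without isolation, and the 3-hydroxyl of 16 is methylated without base.
- The ester of 12 and 13 is (1R,2S,5R)-menthyl. 13 is (2R,3R), with ring B cis to the hydroxyl and C2 configured as in 18.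
- The triplet and the biradical of step 8 are excited-state species; they are described in the step and not numbered.

## Route

Step 1
Reactants: 1 2,3-dihydroxy-4-methoxybenzaldehyde; 2 dichlorodiphenylmethane
Product: 3 7-methoxy-2,2-diphenyl-1,3-benzodioxole-4-carbaldehyde
Conditions: Ph2O, 170 °C, N2 stream
Reagents that add atoms: none
Why: Ketal formation from a geminal dichloride and a catechol (two substitutions through the chlorodiphenylmethyl cation, HCl expelled); the aldehyde is inert under these neutral, anhydrous conditions.

Step 2
Reactants: 3 7-methoxy-2,2-diphenyl-1,3-benzodioxole-4-carbaldehyde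
Product: 4 (7-methoxy-2,2-diphenyl-1,3-benzodioxol-4-yl)methanol
Conditions: NaBH4, MeOH–THF, 0 °C
Reagents that add atoms: none
Why: Hydride reduction of an aryl aldehyde; the ketal and the methyl ether are inert.

Step 3
Reactants: 5 2',6'-dihydroxy-4'-methoxyacetophenone
Product: 7 1-(2,3,6-trihydroxy-4-methoxyphenyl)ethanone, via potassium aryl sulfate 6 (not isolated)
Conditions: K2S2O8, aq NaOH, 0 °C to rt; then aq HCl, 90 °C, under N2
Reagents that add atoms: K2S2O8 (potassium peroxodisulfate), [K+].[K+].[O-]S(=O)(=O)OOS(=O)(=O)[O-]
Why: Elbs persulfate oxidation: the phenoxide attacks a peroxide oxygen through the carbon para to a hydroxyl, and because the two ring CH positions of 5 are equivalent only one aryl sulfate 6 can form. Acid hydrolysis of the sulfate frees the new hydroxyl, which is the future O6.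

Step 4
Reactants: 7 1-(2,3,6-trihydroxy-4-methoxyphenyl)ethanone; 2 dichlorodiphenylmethane
Product: 8 1-(5-hydroxy-7-methoxy-2,2-diphenyl-1,3-benzodioxol-4-yl)ethanone
Conditions: Ph2O, 170 °C, N2 stream
Reagents that add atoms: none
Why: Catechol ketalisation as in step 1; only the vicinal hydroxyls can close a five-membered dioxole, so the hydroxyl that stays free is the one ortho to acetyl and para to the new oxygen, which is O1. Any acyclic adduct at that hydroxyl is hydrolysed on work-up.

Step 5
Reactants: 8 1-(5-hydroxy-7-methoxy-2,2-diphenyl-1,3-benzodioxol-4-yl)ethanone; 4 (7-methoxy-2,2-diphenyl-1,3-benzodioxol-4-yl)methanol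
Product: 9 1-{7-methoxy-5-[(7-methoxy-2,2-diphenyl-1,3-benzodioxol-4-yl)methoxy]-2,2-diphenyl-1,3-benzodioxol-4-yl}ethanone
Conditions: PPh3, DIAD, THF, 0 °C to rt
Reagents that add atoms: none
Why: Mitsunobu etherification: the ortho-acyl phenol is acidic enough to protonate the betaine and its phenoxide displaces the activated primary benzylic oxygen. The conditions are neutral, so the acid-labile ketals and the new electron-rich benzyl aryl ether survive.

Step 6
Reactants: 9 1-{7-methoxy-5-[(7-methoxy-2,2-diphenyl-1,3-benzodioxol-4-yl)methoxy]-2,2-diphenyl-1,3-benzodioxol-4-yl}ethanone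
Product: 10 2-{7-methoxy-5-[(7-methoxy-2,2-diphenyl-1,3-benzodioxol-4-yl)methoxy]-2,2-diphenyl-1,3-benzodioxol-4-yl}-2-oxoacetic acid
Conditions: SeO2, pyridine, 100 °C; filtration, then cold aq citric acid
Reagents that add atoms: SeO2 (selenium dioxide), O=[Se]=O
Why: Riley-type SeO2 oxidation of an aryl methyl ketone, which in pyridine runs through the aryl glyoxal to the aryl glyoxylic acid. The ether methylene is far less reactive toward SeO2 than the enolisable acetyl group, and the basic medium spares the ketals and the benzyl aryl ether.

Step 7
Reactants: 10 2-{7-methoxy-5-[(7-methoxy-2,2-diphenyl-1,3-benzodioxol-4-yl)methoxy]-2,2-diphenyl-1,3-benzodioxol-4-yl}-2-oxoacetic acid; 11 (−)-menthol, (1R,2S,5R)-2-isopropyl-5-methylcyclohexanol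
Product: 12 (1R,2S,5R)-menthyl 2-{7-methoxy-5-[(7-methoxy-2,2-diphenyl-1,3-benzodioxol-4-yl)methoxy]-2,2-diphenyl-1,3-benzodioxol-4-yl}-2-oxoacetate
Conditions: DCC, DMAP (cat.), CH2Cl2, 0 °C to rt
Reagents that add atoms: none
Why: Steglich esterification of the α-keto acid with a secondary alcohol under neutral conditions; the carbinol carbon of 11 is not involved, so the auxiliary keeps its configuration.

Step 8
Reactants: 12 (1R,2S,5R)-menthyl 2-{7-methoxy-5-[(7-methoxy-2,2-diphenyl-1,3-benzodioxol-4-yl)methoxy]-2,2-diphenyl-1,3-benzodioxol-4-yl}-2-oxoacetate
Product: 13 (1R,2S,5R)-menthyl (2R,3R)-3-hydroxy-6-methoxy-2-(7-methoxy-2,2-diphenyl-1,3-benzodioxol-4-yl)-4,5-(diphenylmethylenedioxy)-2,3-dihydrobenzofuran-3-carboxylate (ring B cis to the hydroxyl)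
Conditions: hν (365 nm), degassed benzene, 0.01 M, 20 °C; then chromatography on silica gel or crystallisation to remove the (2S,3S) diastereomer
Reagents that add atoms: none
Why: Norrish–Yang photocyclisation: excitation of the glyoxylate ketone and intersystem crossing give a triplet with oxygen-radical character (the 2,6-dioxygenated ring A is twisted out of conjugation, which preserves the n,π* nature), and this abstracts one C2 hydrogen of the O1–CH2 group through a seven-membered transition state (1,6-hydrogen transfer). The 1,5-biradical so formed (ketyl carbon C4 and α-aryloxybenzyl carbon C2) recombines after spin inversion, making the C2–C4 bond and closing the dihydrofuran ring by radical–radical coupling (five-membered closure of a 1,5-biradical). The closest known reaction type is the photocyclisation of ortho-benzyloxyaryl ketones and glyoxylates to 3-hydroxy-2-aryl-2,3-dihydrobenzofurans. The relative configuration of the two new stereocentres is set in the biradical, where ring B turns away from the bulky menthyl ester as the bond forms, so that ring B ends up cis to the hydroxyl. The absolute configuration at C2 is only weakly biased by the remote auxiliary, so the (2R,3R) and (2S,3S) cis products are expected in comparable amounts and the menthyl group serves to make them separable diastereomers. The step needs site selectivity for the C2 hydrogens: both ketal carbons are quaternary, the methoxy groups are out of reach, and abstraction of the menthyl O–CH hydrogen (the Norrish type 2 path of alkyl glyoxylates) should be much slower than abstraction of a benzylic hydrogen that is also α to oxygen. Light of 365 nm is absorbed only by the α-keto ester, so 13, which no longer has this chromophore, should not be photolysed further, and degassing prevents capture of the biradical by oxygen.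

Step 9
Reactants: 13 (1R,2S,5R)-menthyl (2R,3R)-3-hydroxy-6-methoxy-2-(7-methoxy-2,2-diphenyl-1,3-benzodioxol-4-yl)-4,5-(diphenylmethylenedioxy)-2,3-dihydrobenzofuran-3-carboxylate
Product: 14 (2R,3S)-3-(hydroxymethyl)-6-methoxy-2-(7-methoxy-2,2-diphenyl-1,3-benzodioxol-4-yl)-4,5-(diphenylmethylenedioxy)-2,3-dihydrobenzofuran-3-ol
Conditions: LiAlH4, THF, 0 °C; aqueous work-up
Reagents that add atoms: none
Why: Hydride reduction of the ester to the primary alcohol with release of the auxiliary; neither stereocentre is touched (the descriptor at C3 changes only because the priorities change).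

Step 10
Reactants: 14 (2R,3S)-3-(hydroxymethyl)-6-methoxy-2-(7-methoxy-2,2-diphenyl-1,3-benzodioxol-4-yl)-4,5-(diphenylmethylenedioxy)-2,3-dihydrobenzofuran-3-ol
Product: 16 (2R,3R)-3-hydroxy-7-methoxy-2-(7-methoxy-2,2-diphenyl-1,3-benzodioxol-4-yl)-5,6-(diphenylmethylenedioxy)chroman-4-one, via hydroxy aldehyde 15 (not isolated)
Conditions: SO3·pyridine, DMSO, iPr2NEt, CH2Cl2, 0 °C; aqueous work-up; then DBU (0.2 equiv), toluene, Ar, 0 °C to rt
Reagents that add atoms: none
Why: Parikh–Doering oxidation of the primary alcohol (the tertiary one cannot be oxidised) gives α-hydroxy aldehyde 15, which with base undergoes the α-ketol (acyloin) rearrangement: the alkoxide at C4 pushes C2 onto the formyl carbon with retention at C2, the carbinol becomes the ring A-conjugated C4 ketone and the ring expands to ring C. The configuration at C3 is under thermodynamic control, because C3 is α to the new ketone and any cis isomer should equilibrate under the same conditions to the trans (2R,3R) isomer with both substituents equatorial.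

Step 11
Reactants: 16 (2R,3R)-3-hydroxy-7-methoxy-2-(7-methoxy-2,2-diphenyl-1,3-benzodioxol-4-yl)-5,6-(diphenylmethylenedioxy)chroman-4-one
Product: 17 (2R,3R)-3,7-dimethoxy-2-(7-methoxy-2,2-diphenyl-1,3-benzodioxol-4-yl)-5,6-(diphenylmethylenedioxy)chroman-4-one
Conditions: MeOTf, 2,6-di-tert-butyl-4-methylpyridine, CH2Cl2, 0 °C to rt
Reagents that add atoms: methyl trifluoromethanesulfonate, COS(=O)(=O)C(F)(F)F
Why: O-Methylation of the only free hydroxyl by a strong methylating agent with a hindered, non-nucleophilic proton scavenger; no enolate is formed, so C3 is not epimerised and ring C is not opened.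

Step 12
Reactants: 17 (2R,3R)-3,7-dimethoxy-2-(7-methoxy-2,2-diphenyl-1,3-benzodioxol-4-yl)-5,6-(diphenylmethylenedioxy)chroman-4-one
Product: 18 (2R,3R)-2-(2,3-dihydroxy-4-methoxyphenyl)-5,6-dihydroxy-3,7-dimethoxychroman-4-one (CNP0075602.1)
Conditions: H2 (1 atm), 10% Pd/C, THF–MeOH, rt, under exclusion of air on work-up
Reagents that add atoms: none
Why: Hydrogenolysis of both diphenylmethylene ketals, whose ketal carbons are doubly benzylic, frees the two catechols under neutral conditions. The O1–C2 bond is benzylic only once and lies in a ring, and the aryl ketone is expected to survive short exposure at atmospheric pressure.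

## Compound list

1 | 2,3-dihydroxy-4-methoxybenzaldehyde | COc1ccc(C=O)c(O)c1O | starting material
2 | dichlorodiphenylmethane | ClC(Cl)(c1ccccc1)c1ccccc1 | starting material
3 | 7-methoxy-2,2-diphenyl-1,3-benzodioxole-4-carbaldehyde | COc1ccc(C=O)c2OC(c3ccccc3)(c3ccccc3)Oc12 | intermediate
4 | (7-methoxy-2,2-diphenyl-1,3-benzodioxol-4-yl)methanol | COc1ccc(CO)c2OC(c3ccccc3)(c3ccccc3)Oc12 | intermediate
5 | 2',6'-dihydroxy-4'-methoxyacetophenone | COc1cc(O)c(C(C)=O)c(O)c1 | starting material
6 | potassium 3-acetyl-2,4-dihydroxy-6-methoxyphenyl sulfate | COc1cc(O)c(C(C)=O)c(O)c1OS(=O)(=O)[O-].[K+] | intermediate (not isolated)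
7 | 1-(2,3,6-trihydroxy-4-methoxyphenyl)ethanone | COc1cc(O)c(C(C)=O)c(O)c1O | intermediate
8 | 1-(5-hydroxy-7-methoxy-2,2-diphenyl-1,3-benzodioxol-4-yl)ethanone | COc1cc(O)c(C(C)=O)c2OC(c3ccccc3)(c3ccccc3)Oc12 | intermediate
9 | 1-{7-methoxy-5-[(7-methoxy-2,2-diphenyl-1,3-benzodioxol-4-yl)methoxy]-2,2-diphenyl-1,3-benzodioxol-4-yl}ethanone | COc1cc(OCc2ccc(OC)c3OC(c4ccccc4)(c4ccccc4)Oc23)c(C(C)=O)c2OC(c3ccccc3)(c3ccccc3)Oc12 | intermediate
10 | 2-{7-methoxy-5-[(7-methoxy-2,2-diphenyl-1,3-benzodioxol-4-yl)methoxy]-2,2-diphenyl-1,3-benzodioxol-4-yl}-2-oxoacetic acid | COc1cc(OCc2ccc(OC)c3OC(c4ccccc4)(c4ccccc4)Oc23)c(C(=O)C(=O)O)c2OC(c3ccccc3)(c3ccccc3)Oc12 | intermediate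
11 | (−)-menthol, (1R,2S,5R)-2-isopropyl-5-methylcyclohexanol | CC(C)[C@@H]1CC[C@@H](C)C[C@H]1O | starting material
12 | (1R,2S,5R)-menthyl 2-{7-methoxy-5-[(7-methoxy-2,2-diphenyl-1,3-benzodioxol-4-yl)methoxy]-2,2-diphenyl-1,3-benzodioxol-4-yl}-2-oxoacetate | COc1cc(OCc2ccc(OC)c3OC(c4ccccc4)(c4ccccc4)Oc23)c(C(=O)C(=O)O[C@@H]2C[C@H](C)CC[C@H]2C(C)C)c2OC(c3ccccc3)(c3ccccc3)Oc12 | intermediate
13 | (1R,2S,5R)-menthyl (2R,3R)-3-hydroxy-6-methoxy-2-(7-methoxy-2,2-diphenyl-1,3-benzodioxol-4-yl)-4,5-(diphenylmethylenedioxy)-2,3-dihydrobenzofuran-3-carboxylate | COc1ccc([C@H]2Oc3cc(OC)c4OC(c5ccccc5)(c5ccccc5)Oc4c3[C@]2(O)C(=O)O[C@@H]2C[C@H](C)CC[C@H]2C(C)C)c2OC(c3ccccc3)(c3ccccc3)Oc12 | intermediate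
14 | (2R,3S)-3-(hydroxymethyl)-6-methoxy-2-(7-methoxy-2,2-diphenyl-1,3-benzodioxol-4-yl)-4,5-(diphenylmethylenedioxy)-2,3-dihydrobenzofuran-3-ol | COc1ccc([C@H]2Oc3cc(OC)c4OC(c5ccccc5)(c5ccccc5)Oc4c3[C@]2(O)CO)c2OC(c3ccccc3)(c3ccccc3)Oc12 | intermediate
15 | (2R,3R)-3-hydroxy-6-methoxy-2-(7-methoxy-2,2-diphenyl-1,3-benzodioxol-4-yl)-4,5-(diphenylmethylenedioxy)-2,3-dihydrobenzofuran-3-carbaldehyde | COc1ccc([C@H]2Oc3cc(OC)c4OC(c5ccccc5)(c5ccccc5)Oc4c3[C@]2(O)C=O)c2OC(c3ccccc3)(c3ccccc3)Oc12 | intermediate (not isolated)
16 | (2R,3R)-3-hydroxy-7-methoxy-2-(7-methoxy-2,2-diphenyl-1,3-benzodioxol-4-yl)-5,6-(diphenylmethylenedioxy)chroman-4-one | COc1ccc([C@H]2Oc3cc(OC)c4OC(c5ccccc5)(c5ccccc5)Oc4c3C(=O)[C@@H]2O)c2OC(c3ccccc3)(c3ccccc3)Oc12 | intermediate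
17 | (2R,3R)-3,7-dimethoxy-2-(7-methoxy-2,2-diphenyl-1,3-benzodioxol-4-yl)-5,6-(diphenylmethylenedioxy)chroman-4-one | COc1ccc([C@H]2Oc3cc(OC)c4OC(c5ccccc5)(c5ccccc5)Oc4c3C(=O)[C@@H]2OC)c2OC(c3ccccc3)(c3ccccc3)Oc12 | intermediate
18 | (2R,3R)-2-(2,3-dihydroxy-4-methoxyphenyl)-5,6-dihydroxy-3,7-dimethoxychroman-4-one | COc1ccc([C@H]2Oc3cc(OC)c(O)c(O)c3C(=O)[C@@H]2OC)c(O)c1O | target

## Step count and least certain steps

Total: 12 steps. Longest linear sequence: 10 steps (steps 3 to 12 from 5; the branch from 1 through steps 1, 2 and 5 to 12 is equally long).

**Step 8 (key step).** The most likely failure is stereochemical. The menthyl group is far from the reacting carbons, so facial discrimination in the biradical closure may be negligible, and the two cis diastereomers may be hard to separate. Hydrogen abstraction from the menthyl O–CH group, or a slow reaction if the triplet gains π,π* character, would lower the efficiency further.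
Fallback: this sets out from 12 and returns at 14. 12 would be irradiated as in step 8, and the crude mixture of 13 and its ring diastereomer, (1R,2S,5R)-menthyl (2S,3S)-3-hydroxy-6-methoxy-2-(7-methoxy-2,2-diphenyl-1,3-benzodioxol-4-yl)-4,5-(diphenylmethylenedioxy)-2,3-dihydrobenzofuran-3-carboxylate F1, would not be separated. It would be reduced with LiAlH4 as in step 9 to 14 together with its enantiomer, the (2S,3R)-diol F2. The enantiomers would then be separated by preparative chromatography on a chiral stationary phase, so that the resolution no longer depends on the auxiliary.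

**Step 10.** The most likely failure is migration of the ring A carbon in competition with C2. The formyl group rotates freely, so both ring bonds at the carbinol carbon can align with the carbonyl; only the conjugation gained in the product favours C2. Base-induced opening of ring C, which would erode C2, is the second concern.
Fallback: this sets out from 15 and returns at 16. The crude ketol mixture, 16 and the regioisomeric 4-hydroxychroman-3-one F3, would be reduced without delay with NaBH4 (MeOH–THF, −40 °C) to the common chroman-3,4-diol F4. The reduction is done at once because C2 of F3 is α to its ketone and would epimerise on standing in base. MnO2 (CH2Cl2, rt) would then oxidise only the benzylic C4 carbinol, giving 16 together with its cis C3 epimer, the (2R,3S)-ketol F5, which brief treatment with catalytic DBU converts to 16. The regiochemistry of the shift thus becomes irrelevant.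

**Step 3.** The most likely failure is low conversion together with oxidative degradation. K2S2O8 also opens radical pathways, and the product is a 1,2,4-trihydroxybenzene that oxidises in air, especially in base.
Fallback: this sets out from 5 and returns at 7. Rieche formylation (Cl2CHOMe, TiCl4, CH2Cl2, 0 °C) at one of the two equivalent ring positions would give 3-acetyl-2,4-dihydroxy-6-methoxybenzaldehyde F6. Dakin oxidation (H2O2, aq NaOH, 0 °C) would then replace the formyl group by hydroxyl.

**Step 5.** The most likely failure is ionisation of the activated, very electron-rich benzylic alcohol, leading to C-benzylation of ring A or self-condensation, combined with slow reaction of the hydrogen-bonded phenol.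
Fallback: this sets out from 4 and returns at 9. 4 would be converted with MsCl and Et3N (CH2Cl2, 0 °C) into 4-(chloromethyl)-7-methoxy-2,2-diphenyl-1,3-benzodioxole F7, used at once to alkylate 8 with K2CO3 in DMF (Williamson ether synthesis).

**Step 12.** The most likely failure is over-reduction, meaning hydrogenolysis of the O1–C2 bond or reduction of the C4 ketone, or incomplete cleavage of the hindered ring A ketal.
Fallback: this sets out from 17 and returns at 18. Both ketals would be hydrolysed with AcOH–H2O (4:1, 90 °C, under Ar), releasing benzophenone. No new intermediate is involved.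

## Further compounds

F1 | step 8 | (1R,2S,5R)-menthyl (2S,3S)-3-hydroxy-6-methoxy-2-(7-methoxy-2,2-diphenyl-1,3-benzodioxol-4-yl)-4,5-(diphenylmethylenedioxy)-2,3-dihydrobenzofuran-3-carboxylate | COc1ccc([C@@H]2Oc3cc(OC)c4OC(c5ccccc5)(c5ccccc5)Oc4c3[C@@]2(O)C(=O)O[C@@H]2C[C@H](C)CC[C@H]2C(C)C)c2OC(c3ccccc3)(c3ccccc3)Oc12
F2 | step 8 | (2S,3R)-3-(hydroxymethyl)-6-methoxy-2-(7-methoxy-2,2-diphenyl-1,3-benzodioxol-4-yl)-4,5-(diphenylmethylenedioxy)-2,3-dihydrobenzofuran-3-ol | COc1ccc([C@@H]2Oc3cc(OC)c4OC(c5ccccc5)(c5ccccc5)Oc4c3[C@@]2(O)CO)c2OC(c3ccccc3)(c3ccccc3)Oc12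
F3 | step 10 | (2R)-4-hydroxy-7-methoxy-2-(7-methoxy-2,2-diphenyl-1,3-benzodioxol-4-yl)-5,6-(diphenylmethylenedioxy)chroman-3-one (C4 epimers) | COc1ccc([C@H]2Oc3cc(OC)c4OC(c5ccccc5)(c5ccccc5)Oc4c3C(O)C2=O)c2OC(c3ccccc3)(c3ccccc3)Oc12
F4 | step 10 | (2R)-7-methoxy-2-(7-methoxy-2,2-diphenyl-1,3-benzodioxol-4-yl)-5,6-(diphenylmethylenedioxy)chromane-3,4-diol (C3 and C4 epimers) | COc1ccc([C@H]2Oc3cc(OC)c4OC(c5ccccc5)(c5ccccc5)Oc4c3C(O)C2O)c2OC(c3ccccc3)(c3ccccc3)Oc12
F5 | step 10 | (2R,3S)-3-hydroxy-7-methoxy-2-(7-methoxy-2,2-diphenyl-1,3-benzodioxol-4-yl)-5,6-(diphenylmethylenedioxy)chroman-4-one | COc1ccc([C@H]2Oc3cc(OC)c4OC(c5ccccc5)(c5ccccc5)Oc4c3C(=O)[C@H]2O)c2OC(c3ccccc3)(c3ccccc3)Oc12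
F6 | step 3 | 3-acetyl-2,4-dihydroxy-6-methoxybenzaldehyde | COc1cc(O)c(C(C)=O)c(O)c1C=O
F7 | step 5 | 4-(chloromethyl)-7-methoxy-2,2-diphenyl-1,3-benzodioxole | COc1ccc(CCl)c2OC(c3ccccc3)(c3ccccc3)Oc12
F0 | step 12 | none | none
A1 | alternative 1 | (2R,3R)-2-[2,3-bis(benzyloxy)-4-methoxyphenyl]-6-(2,3-dimethoxy-4-oxocyclobut-2-en-1-yl)-3-methoxy-2,3-dihydro-4H-pyran-4-one | COc1ccc([C@H]2OC(C3C(=O)C(OC)=C3OC)=CC(=O)[C@@H]2OC)c(OCc2ccccc2)c1OCc1ccccc1
A2 | alternative 1 | (2R,3R)-2',3'-bis(benzyloxy)-5-hydroxy-3,6,7,4'-tetramethoxyflavanone | COc1ccc([C@H]2Oc3cc(OC)c(OC)c(O)c3C(=O)[C@@H]2OC)c(OCc2ccccc2)c1OCc1ccccc1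
A3 | alternative 2 | (R)-2-[2,3-bis(benzyloxy)-4-methoxyphenyl]-2-[3,4-bis(benzyloxy)-2-formyl-5-methoxyphenoxy]acetaldehyde | COc1ccc([C@H](C=O)Oc2cc(OC)c(OCc3ccccc3)c(OCc3ccccc3)c2C=O)c(OCc2ccccc2)c1OCc1ccccc1
A4 | alternative 2 | (2R,3R)-5,6,2',3'-tetrakis(benzyloxy)-3-hydroxy-7,4'-dimethoxyflavanone | COc1ccc([C@H]2Oc3cc(OC)c(OCc4ccccc4)c(OCc4ccccc4)c3C(=O)[C@@H]2O)c(OCc2ccccc2)c1OCc1ccccc1
A5 | alternative 3 | (2R,3R)-3-[2,3-bis(benzyloxy)-4-methoxyphenyl]-1-(2,3-dihydroxy-4-methoxyphenyl)-3-hydroxy-2-methoxypropan-1-one | COc1ccc([C@@H](O)[C@@H](OC)C(=O)c2ccc(OC)c(O)c2O)c(OCc2ccccc2)c1OCc1ccccc1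
A6 | alternative 3 | (2R,3R)-3-[2,3-bis(benzyloxy)-4-methoxyphenyl]-3-hydroxy-2-methoxy-1-(4-methoxy-5,6-dioxocyclohexa-1,3-dien-1-yl)propan-1-one | COc1ccc([C@@H](O)[C@@H](OC)C(=O)C2=CC=C(OC)C(=O)C2=O)c(OCc2ccccc2)c1OCc1ccccc1
A7 | alternative 3 | (2R,3R)-2',3'-bis(benzyloxy)-5,6-dihydroxy-3,7,4'-trimethoxyflavanone | COc1ccc([C@H]2Oc3cc(OC)c(O)c(O)c3C(=O)[C@@H]2OC)c(OCc2ccccc2)c1OCc1ccccc1
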